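**Atom labels:** C1–C6 = hexanoic acid chain; C1'–C7' = tether from C2 to the ketone carbon; O1r–C6r = ring atoms.

**Plan**
1. The hardest part is the joining, not any single stereocentre: three stereochemical islands (C2–C3–C4, C4', C6r) are separated by inert methylene runs and meet the ring at the acidic, chelating C7'/C2r/C4r tricarbonyl. Classical acyl transfer reaches this only from a C7' acid with C3–OH and C1 protected.
2. Retrosynthetic cuts: C6'–C7' (alkene hydroacylation, key step), C2–C1' (dianion alkylation), C2–C3 (Claisen condensation, then asymmetric hydrogenation), and in the ring C3r–C4r and O1r–C2r (Claisen condensation, lactonisation).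
3. Enabling feature: on the dihydropyranone ring the enolic C4r–OH flanks C3r, so C7' can enter as a formyl group that is a vinylogous salicylaldehyde (O4r–Rh chelate). The C5'–C6' ethylene next to the C4' methine is the vinyl group of citronellene, whose other alkene is cut to give the C1' electrophile.
4. Forward order: the triad ester is built first (C4–C3, then C2 together with the C1'–C6' alkenyl chain). The only ring is made separately (lactone, then formylation at C3r). The C6'–C7' union and ester cleavage follow; no hydroxyl is ever protected.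
5. Stereochemistry: C4 from (S)-2-methylbutanoic acid; C3 from (R)-BINAP–Ru hydrogenation; C2 from 1,2-induction in the chelated dianion (anti); C4' from (S)-citronellene; C6r from ethyl (R)-3-hydroxybutanoate.

Key step: step 10

Assumption: the acyl-dione is handled as the 3-acyl-4-hydroxy enol tautomer written in the target SMILES, and compounds 1, 6 and 12 are taken as commercial in high enantiomeric purity.

**Step 1**
Reactants: 1 (S)-2-methylbutanoic acid; 2 tert-butyl acetate
Product: 4 tert-butyl (4S)-4-methyl-3-oxohexanoate, via acyl imidazolide 3 (not isolated)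
Conditions: CDI, THF, rt; then added to LiCH2CO2tBu (from 2, LDA, 2.5 equiv, THF, −78 °C), −78 → −40 °C; aq. NH4Cl
Reagents that add atoms: 1,1'-carbonyldiimidazole, O=C(n1ccnc1)n1ccnc1 (imidazol-1-yl of intermediate 3 only; none of its atoms remain in 4)
Why: Crossed Claisen condensation of an ester enolate with an acyl imidazolide; the β-keto ester is deprotonated at C2 as it forms, which should protect the C4 stereocentre from enolisation, and no new stereocentre arises.

**Step 2**
Reactants: 4 tert-butyl (4S)-4-methyl-3-oxohexanoate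
Product: 5 tert-butyl (3S,4S)-3-hydroxy-4-methylhexanoate
Conditions: H2 (10 bar), RuCl2[(R)-BINAP] (0.5 mol %), MeOH, 50 °C
Reagents that add atoms: none
Why: Noyori asymmetric hydrogenation of a β-keto ester, in which the ester-chelated ketone takes hydride under catalyst control; (R)-BINAP should give the (R)-3-hydroxybutanoate sense, which carries the descriptor 3S here because sec-butyl outranks C2.

**Step 3**
Reactants: 6 (S)-3,7-dimethylocta-1,6-diene ((S)-β-citronellene)
Product: 8 (S)-4-methylhex-5-en-1-ol, via aldehyde 7 (not isolated)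
Conditions: O3 (1.0 equiv, Sudan III end point), CH2Cl2/MeOH 4:1, −78 °C; then NaBH4 (excess), −78 → 0 °C
Reagents that add atoms: ozone, [O-][O+]=O
Why: Chemoselective ozonolysis with reductive work-up; the electron-rich trisubstituted alkene should react far faster than the vinyl group, and the C4' stereocentre is not involved.

**Step 4**
Reactants: 8 (S)-4-methylhex-5-en-1-ol
Product: 9 (S)-6-iodo-3-methylhex-1-ene
Conditions: PPh3, I2, imidazole, CH2Cl2, 0 °C → rt
Reagents that add atoms: iodine, II
Why: Appel-type iodination of a primary alcohol by SN2 at CH2, remote from the stereocentre.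

**Step 5**
Reactants: 5 tert-butyl (3S,4S)-3-hydroxy-4-methylhexanoate; 9 (S)-6-iodo-3-methylhex-1-ene
Product: 11 tert-butyl (2R,3R,4S)-3-hydroxy-4-methyl-2-[(4S)-4-methylhex-5-en-1-yl]hexanoate, via dilithium dianion 10 (not isolated)
Conditions: LDA (2.2 equiv), THF, −78 → −30 °C; then 9 (1.3 equiv), DMPU, −30 → 0 °C; aq. NH4Cl
Reagents that add atoms: lithium diisopropylamide, [Li+].CC(C)[N-]C(C)C (lithium of intermediate 10 only; none remains in 11)
Why: Fráter–Seebach alkylation; in the lithium-chelated (Z)-enolate alkoxide the iodide should approach the face anti to the sec-butyl group on the six-membered chelate, which sets C2 as R (2,3-anti).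

**Step 6**
Reactants: 12 ethyl (R)-3-hydroxybutanoate; 2 tert-butyl acetate
Product: 13 tert-butyl (5R)-5-hydroxy-3-oxohexanoate
Conditions: 2 (3.5 equiv), LDA (3.6 equiv), THF, −78 °C; then 12, −78 → −30 °C; aq. NH4Cl
Reagents that add atoms: none
Why: Crossed Claisen condensation of excess lithium tert-butyl acetate enolate with the unprotected β-hydroxy ester (first equivalent forms the alkoxide, the last deprotonates the product); the carbinol centre is untouched.

**Step 7**
Reactants: 13 tert-butyl (5R)-5-hydroxy-3-oxohexanoate
Product: 15 (6R)-4-hydroxy-6-methyl-5,6-dihydro-2H-pyran-2-one, via hydroxy keto acid 14 (not isolated)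
Conditions: TFA, CH2Cl2, 0 °C → rt
Reagents that add atoms: none
Why: Acidolysis of the tert-butyl ester followed by 6-exo-trig lactonisation of the δ-hydroxy β-keto acid, which should outrun decarboxylation; the C6r–O bond is retained.

**Step 8**
Reactants: 15 (6R)-4-hydroxy-6-methyl-5,6-dihydro-2H-pyran-2-one
Product: 16 (6R)-3-[(dimethylamino)methylidene]-6-methyloxane-2,4-dione
Conditions: Me2NCH(OMe)2 (1.2 equiv), THF, 0 °C → rt
Reagents that add atoms: N,N-dimethylformamide dimethyl acetal, COC(OC)N(C)C
Why: Aminomethylenation of the active C3r methylene of a cyclic 1,3-dicarbonyl with an amide acetal, a condensation that runs without added base.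

**Step 9**
Reactants: 16 (6R)-3-[(dimethylamino)methylidene]-6-methyloxane-2,4-dione
Product: 17 (6R)-4-hydroxy-6-methyl-2-oxo-5,6-dihydro-2H-pyran-3-carbaldehyde
Conditions: 1 M aq. HCl, THF, rt
Reagents that add atoms: water, O
Why: Hydrolysis of a vinylogous amide by addition–elimination of water at the aminomethylene carbon, driven by protonation of dimethylamine and by formation of the strongly hydrogen-bonded formyl enol.

**Step 10**
Reactants: 11 tert-butyl (2R,3R,4S)-3-hydroxy-4-methyl-2-[(4S)-4-methylhex-5-en-1-yl]hexanoate; 17 (6R)-4-hydroxy-6-methyl-2-oxo-5,6-dihydro-2H-pyran-3-carbaldehyde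
Product: 18 tert-butyl (2R,3R,4S)-3-hydroxy-2-[(4S)-7-[(6R)-4-hydroxy-6-methyl-2-oxo-5,6-dihydro-2H-pyran-3-yl]-4-methyl-7-oxoheptyl]-4-methylhexanoate
Conditions: 17 (1.3 equiv), [Rh(cod)OMe]2 (2.5 mol %), BINOL-derived phosphoramidite (MonoPhos type, 6 mol %), K3PO4 (0.5 equiv), degassed THF, 60 °C
Reagents that add atoms: none
Why: Proposed new method: deprotonated 17 should bind Rh(I) through O4r, which places the formyl C7'–H next to the metal; oxidative addition then gives a five-membered acyl(hydrido)rhodacycle (Rh–C7'(=O)–C3r=C4r–O4r), the vinyl group of 11 inserts into Rh–H with Rh going to C6', and C–C reductive elimination forms the C6'–C7' bond. The closest known reaction type is the Rh/phosphoramidite-catalysed, linear-selective intermolecular hydroacylation of unactivated 1-alkenes with salicylaldehydes, of which the C4r-enol/C3r-formyl pair is the non-aromatic, vinylogous counterpart. No ring is closed and no stereocentre is formed. The step needs anti-Markovnikov insertion and no chain walking into C4'; the methyl branch at C4' should keep Rh off C5', and without a Rh–C5' species there is no β-hydride path to the C4' methine. It also needs C–H addition to outrun decarbonylation, which the O4r chelate should secure by saturating the acyl hydride, as the phenoxide does for salicylaldehydes. The free C3–OH, the tert-butyl ester and the lactone should be spectators under the weak base.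

**Step 11**
Reactants: 18 tert-butyl ester of the target (name as in step 10)
Product: 19 (2R,3R,4S)-3-hydroxy-2-[(4S)-7-[(6R)-4-hydroxy-6-methyl-2-oxo-5,6-dihydro-2H-pyran-3-yl]-4-methyl-7-oxoheptyl]-4-methylhexanoic acid (target)
Conditions: TFA/CH2Cl2 1:4, 0 °C → rt
Reagents that add atoms: none
Why: Acidolysis of a tert-butyl ester by E1 loss of 2-methylpropene; the acid-stable acyl-dione and the β-hydroxy acid should survive, and no base touches C2 or the lactone.

**Compound list**
1 | (S)-2-methylbutanoic acid | CC[C@H](C)C(=O)O | starting material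
2 | tert-butyl acetate | CC(=O)OC(C)(C)C | starting material
3 | (S)-1-(1H-imidazol-1-yl)-2-methylbutan-1-one | CC[C@H](C)C(=O)n1ccnc1 | intermediate
4 | tert-butyl (4S)-4-methyl-3-oxohexanoate | CC[C@H](C)C(=O)CC(=O)OC(C)(C)C | intermediate
5 | tert-butyl (3S,4S)-3-hydroxy-4-methylhexanoate | CC[C@H](C)[C@@H](O)CC(=O)OC(C)(C)C | intermediate
6 | (S)-3,7-dimethylocta-1,6-diene | CC(C)=CCC[C@H](C)C=C | starting material
7 | (S)-4-methylhex-5-enal | O=CCC[C@H](C)C=C | intermediate
8 | (S)-4-methylhex-5-en-1-ol | OCCC[C@H](C)C=C | intermediate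
9 | (S)-6-iodo-3-methylhex-1-ene | ICCC[C@H](C)C=C | intermediate
10 | dilithium alkoxide (Z)-enolate of 5 | [Li+].[Li+].CC[C@H](C)[C@@H]([O-])/C=C(\[O-])OC(C)(C)C | intermediate
11 | tert-butyl (2R,3R,4S)-3-hydroxy-4-methyl-2-[(4S)-4-methylhex-5-en-1-yl]hexanoate | CC[C@H](C)[C@@H](O)[C@@H](CCC[C@H](C)C=C)C(=O)OC(C)(C)C | intermediate
12 | ethyl (R)-3-hydroxybutanoate | CCOC(=O)C[C@@H](C)O | starting material
13 | tert-butyl (5R)-5-hydroxy-3-oxohexanoate | CC(C)(C)OC(=O)CC(=O)C[C@@H](C)O | intermediate
14 | (5R)-5-hydroxy-3-oxohexanoic acid | OC(=O)CC(=O)C[C@@H](C)O | intermediate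
15 | (6R)-4-hydroxy-6-methyl-5,6-dihydro-2H-pyran-2-one | O=C1C=C(O)C[C@@H](C)O1 | intermediate
16 | (6R)-3-[(dimethylamino)methylidene]-6-methyloxane-2,4-dione | CN(C)C=C1C(=O)C[C@@H](C)OC1=O | intermediate
17 | (6R)-4-hydroxy-6-methyl-2-oxo-5,6-dihydro-2H-pyran-3-carbaldehyde | O=CC1=C(O)C[C@@H](C)OC1=O | intermediate
18 | tert-butyl (2R,3R,4S)-3-hydroxy-2-[(4S)-7-[(6R)-4-hydroxy-6-methyl-2-oxo-5,6-dihydro-2H-pyran-3-yl]-4-methyl-7-oxoheptyl]-4-methylhexanoate | CC[C@H](C)[C@@H](O)[C@@H](CCC[C@H](C)CCC(=O)C1=C(O)C[C@@H](C)OC1=O)C(=O)OC(C)(C)C | intermediate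
19 | (2R,3R,4S)-3-hydroxy-2-[(4S)-7-[(6R)-4-hydroxy-6-methyl-2-oxo-5,6-dihydro-2H-pyran-3-yl]-4-methyl-7-oxoheptyl]-4-methylhexanoic acid | CC[C@H](C)[C@@H](O)[C@@H](CCC[C@H](C)CCC(=O)C1=C(O)C[C@@H](C)OC1=O)C(=O)O | target

**Step count**
Total: 11 steps. Longest linear sequence: 6 steps (steps 6, 7, 8, 9, 10, 11, from ethyl (R)-3-hydroxybutanoate 12).

**Steps most likely to fail**

1. Step 10 (Proposed new method). The acyl-rhodium hydride may lose CO instead of inserting the alkene, which would stop the catalyst as a rhodium carbonyl. The tricarbonyl anion may also rest as an unreactive O,O-chelate. Reversible Markovnikov insertion could walk the alkene into C4' and erase that stereocentre. The fallback uses known chemistry, sets out from 11 and comes back at 18. Linear-selective hydroformylation of the vinyl group (Rh(acac)(CO)2, Xantphos, CO/H2, toluene, 80 °C) should give tert-butyl (2R,3R,4S)-3-hydroxy-4-methyl-2-[(4S)-4-methyl-7-oxoheptyl]hexanoate F1. Pinnick oxidation (NaClO2, NaH2PO4, 2-methyl-2-butene, tBuOH/H2O) should give (4S,8R,9R,10S)-8-(tert-butoxycarbonyl)-9-hydroxy-4,10-dimethyldodecanoic acid F2. Coupling with 15 (DCC, DMAP, CH2Cl2) should give the enol ester (6R)-6-methyl-2-oxo-5,6-dihydro-2H-pyran-4-yl (4S,8R,9R,10S)-8-(tert-butoxycarbonyl)-9-hydroxy-4,10-dimethyldodecanoate F3, which DMAP should convert in the same flask by Fries-type O→C acyl migration into 18. The hindered C3–OH is expected not to compete with the far more acidic enol of 15.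

2. Step 5. SN2 of the unactivated primary iodide on the aggregated dianion may be slow, so that E2 of 9 and proton transfer compete. The higher temperature then needed may erode the anti selectivity. The fallback sets out from 4 and 9 and comes back at 11. C-Alkylation of the β-keto ester 4 with 9 (K2CO3, DMF, rt) should give tert-butyl (4S)-4-methyl-2-[(4S)-4-methylhex-5-en-1-yl]-3-oxohexanoate F4 as a mixture of C2 epimers. An anti-selective ketoreductase chosen from a screening panel (NADP+, glucose/glucose dehydrogenase, phosphate buffer pH 7/DMSO, 30 °C) should then reduce it with dynamic kinetic resolution. C2 epimerises through the β-keto ester enol while only the (2R)-epimer is reduced to the (3R)-alcohol; C4 is far less acidic and should hold.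

3. Step 9. Aqueous acid may open the lactone or trigger β-elimination across C5r–C6r, and the formyl group may be lost by retro-Claisen cleavage before the vinylogous amide is fully hydrolysed. The fallback sets out from 15 and comes back at 17. Ethoxymethylenation (HC(OEt)3, Ac2O, 90 °C) should give (6R)-3-(ethoxymethylidene)-6-methyloxane-2,4-dione F5. This vinylogous ester should hydrolyse in THF/water at rt without added acid or base, in place of hydrolysis of the much less reactive vinylogous amide.

**Further compounds**
F1 | step 10 | tert-butyl (2R,3R,4S)-3-hydroxy-4-methyl-2-[(4S)-4-methyl-7-oxoheptyl]hexanoate | CC[C@H](C)[C@@H](O)[C@@H](CCC[C@H](C)CCC=O)C(=O)OC(C)(C)C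
F2 | step 10 | (4S,8R,9R,10S)-8-(tert-butoxycarbonyl)-9-hydroxy-4,10-dimethyldodecanoic acid | CC[C@H](C)[C@@H](O)[C@@H](CCC[C@H](C)CCC(=O)O)C(=O)OC(C)(C)C
F3 | step 10 | (6R)-6-methyl-2-oxo-5,6-dihydro-2H-pyran-4-yl (4S,8R,9R,10S)-8-(tert-butoxycarbonyl)-9-hydroxy-4,10-dimethyldodecanoate | CC[C@H](C)[C@@H](O)[C@@H](CCC[C@H](C)CCC(=O)OC1=CC(=O)O[C@H](C)C1)C(=O)OC(C)(C)C
F4 | step 5 | tert-butyl (4S)-4-methyl-2-[(4S)-4-methylhex-5-en-1-yl]-3-oxohexanoate (C2 epimers) | CC[C@H](C)C(=O)C(CCC[C@H](C)C=C)C(=O)OC(C)(C)C
F5 | step 9 | (6R)-3-(ethoxymethylidene)-6-methyloxane-2,4-dione | CCOC=C1C(=O)C[C@@H](C)OC1=O
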